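Remark on the chemistry: prenyl stands for 3-methylbut-2-en-1-yl; the benzofuran is numbered O1, C2, C3, C3a–C7a (ring A = C3a–C7a) and the resorcinol C1′–C6′ (ring B); methoxyethyne is assumed not to be a stock chemical and is made in step 9.

## Analysis of the target

The target is a 2-arylbenzofuran. Ring A carries OH at C6 and a prenyl group at C7, the furan ring is unsubstituted at C3, and C2 is bonded to C1′ of ring B. Ring B is a resorcinol with OH at C3′ and C5′, H at C4′, and prenyl groups at C2′ and C6′, on both sides of the biaryl bond. There is no stereocentre, and the three side-chain alkenes are trisubstituted with two identical methyl ends, so no configuration has to be set in the final compound. Every prenyl group sits ortho to a phenol: acid closes 2,2-dimethylchromans, quinone oxidants give chromenes, and hydrogenation or strong Lewis acids cannot be used late. The hard part is regiocontrol: C2′ and C6′ are the most hindered positions of a preformed biaryl, and C7 lies between two oxygens. The strategy rests on the pattern of ring B: oxygen on C3′ and C5′ with C4′–H between them, and three contiguous carbon substituents on C6′, C1′ and C2′. This is the pattern formed when a fully substituted vinylketene (C3′, C6′, C1′, C2′) takes up the two carbons of an alkoxyacetylene (C4′, C5′).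

## Retrosynthetic reasoning

**Unmasking.** Target 32 is taken back to acetal 31, to the bis(methyl ether) 30 and to phenol 29; only O–C bonds of protecting groups are cut. The ring construction delivers O3′ as a free phenol and O5′ as an alkyl ether. A sulfur nucleophile will not dealkylate O5′ next to an ionised O3′, because a resorcinol monoether stops at the phenoxide stage. Acids strong enough to cleave an aryl alkyl ether would close chromans. O3′ is therefore capped as a neutral acetal (30), both methyl ethers (O6 on ring A, O5′ on ring B) are removed in one SN2 step (31), and weak acid removes the acetal. Methyl is chosen for O5′ because SN2 dealkylation is far faster at methyl than at a higher alkyl group. Methyl is chosen for O6 because it directs the metalation at C7 and leaves in the same step, whereas a silyl ether would do neither reliably.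

**Ring B.** Phenol 29 is cut at C3′–C4′, C5′–C6′ and C2′–C3′ into diazo ketone 21 and methoxyethyne 24. Cutting here means that no substituent is ever introduced onto a crowded arene: both prenyl groups and the benzofuranyl group are already on the open chain. The forward reaction has to turn 21 into vinylketene 25, add 24 across the ketene with the oxygen-bearing carbon on the ketene α-carbon (26), and carry 26 through ring opening (27) and 6π closure (28) to 29. Ynol ether 24 has no β-hydrogen and so cannot fragment to ketene during the thermal stage.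

**Diazo group.** Diazo ketone 21 goes back to ketone 19 by removal of N2 from C5. C5 is the only enolisable α-carbon of 19, so diazo transfer after activation is regiochemically unambiguous.

**Ketone.** Ketone 19 is cut at C5–C6 into Weinreb amide 16 and Grignard reagent 18 (from bromide 17); 16 comes from ester 15. This brings in the second five-carbon chain as a commercial homoprenyl unit and keeps the enone masked until work-up.

**Aryl–vinyl bond.** Ester 15 is cut between C2 of the benzofuran and the alkene carbon into organozinc 14 (from 7 through 13) and vinyl bromide 12. A stereoretentive coupling is preferred to a base-mediated condensation because it fixes the E geometry and does not expose the skipped diene to base. Bromide 12 comes from aldehyde 10 (from alcohol 8) and bromo ylide 11 (from ylide 9).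

**Ring A.** Benzofuran 7 is cut at C7–CH2 into aryllithium 5 and prenyl bromide 4. C7 is flanked by two oxygens and is the natural site of directed metalation once C2, the kinetically most acidic position, is blocked by a silyl group (3, from 1 through 2). The block is removed afterwards (6 to 7).

**Ynol ether.** Methoxyethyne 24 comes from chloroacetal 22 through acetylide 23 by double elimination.

## Alternatives that were turned down

**Alternative 1:** The disconnection is at O1–C2 and C2–C3 of a 2,3-dihydrobenzofuran. In the forward step a carbonate base releases an ortho-quinone methide of ring A from ammonium salt A1 and an ylide of ring B from sulfonium salt A2; conjugate addition and displacement of the sulfide give dihydrobenzofuran A3 in a formal [4+1] annulation.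
- For: two complete arenes are joined at room temperature without metal or light. On convergence and mildness of the union this is stronger than the chosen route.
- Against: A2 is already the hexasubstituted ring B, so the crowded pattern still has to be built by stepwise substitution. The ylide carbon of A2 lies between two ortho prenyl groups, which hinders both the addition and the ring closure. A3 is at the wrong oxidation level, and the furan double bond must be introduced by dehydrogenation in a molecule with six benzylic or allylic CH2 groups. Three acetals must then be removed with acid beside prenyl groups.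
- Comparison: the chosen strategy is longer and needs a photochemical step, but it makes ring B by construction and reaches the aromatic oxidation level directly.

**Alternative 2:** The disconnection is at the three aryl–CH2 bonds (C2′, C6′, C7), traced back to the O–C bonds of the tris(1,1-dimethylallyl) ether A4, whose ester blocks the carbon between the ring B oxygens. In the forward step heating in a high-boiling aniline performs three aromatic Claisen rearrangements to A5.
- For: the biaryl core is simple and symmetrical and all three prenyl groups arrive in one operation. On step count it is clearly stronger.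
- Against: three [3,3] shifts must all succeed in one molecule, two of them into positions next to the biaryl bond. On ring A both C5 and C7 are open. Tertiary allyl aryl ethers lose isoprene on heating, and the ortho-prenylphenols formed can close chromans at the temperature needed. The ester of A5 must finally be hydrolysed and decarboxylated under conditions that threaten the prenyl groups.
- Comparison: the chosen route places each prenyl group by an unambiguous bond construction, at the cost of more steps.

**Alternative 3:** The disconnection is at C3–C3a. In the forward step zerovalent palladium inserts into the vinyl C–Br bond of bromovinyl ether A6, carboxylate-assisted palladation of the only free ortho C–H of the aryloxy ring follows, and reductive elimination gives A7, the tris(methoxymethyl) ether of the target.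
- For: the furan forms at the right oxidation level, the regiochemistry on ring A cannot go wrong, and one deprotection ends the synthesis. On end-game length and regiochemical certainty it is stronger.
- Against: ring B must again be prefabricated as a hexasubstituted arene, here as a bromoalkyne between two prenyl groups to which a phenol must add. The vinylpalladium centre of A6 lies five or six atoms from the ortho prenyl alkenes, so Heck-type carbopalladation competes with the slower C–H cleavage. Acid removal of three acetals beside prenyl groups remains.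
- Comparison: the chosen strategy never needs a preformed ring B and has no metal–carbon intermediate near the prenyl alkenes, but its last three steps are longer.

Key step: step 10

## Route

Step 1
Reactants: 1 6-methoxy-1-benzofuran
Product: 3 (6-methoxy-1-benzofuran-2-yl)trimethylsilane, via 2-lithio-6-methoxybenzofuran 2 (not isolated)
Conditions: n-BuLi, THF, −78 °C; Me3SiCl, −78 °C → rt
Reagents that add atoms: chlorotrimethylsilane, C[Si](C)(C)Cl
Why: Benzofuran is lithiated kinetically at C2, the furan position next to oxygen, and silylation of the anion (lithiation/electrophilic quench) blocks this site so that the next metalation must occur elsewhere.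

Step 2
Reactants: 3 (6-methoxy-1-benzofuran-2-yl)trimethylsilane; 4 1-bromo-3-methylbut-2-ene (prenyl bromide)
Product: 6 (6-methoxy-7-prenyl-1-benzofuran-2-yl)trimethylsilane, via 7-lithio-6-methoxy-2-(trimethylsilyl)benzofuran 5 (not isolated)
Conditions: n-BuLi, TMEDA, THF, 0 °C; CuBr·SMe2 (20 mol%), then 4, −78 °C → rt
Reagents that add atoms: none
Why: Directed ortho-metalation: with C2 blocked, C7–H is the only proton flanked by two oxygens (the methoxy group and the ring oxygen), as at C2 of 1,3-dimethoxybenzene, and copper-catalysed SN2 allylation of the aryllithium should give the linear prenyl group.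

Step 3
Reactants: 6 (6-methoxy-7-prenyl-1-benzofuran-2-yl)trimethylsilane
Product: 7 6-methoxy-7-prenyl-1-benzofuran
Conditions: Bu4NF·3H2O, THF, rt → 50 °C
Reagents that add atoms: none
Why: Fluoride-induced protodesilylation of a 2-silylbenzofuran frees C2; the methyl ether and the prenyl alkene are inert to fluoride.

Step 4
Reactants: 8 4-methylpent-3-en-1-ol; 9 ethyl (triphenylphosphoranylidene)acetate
Product: 12 ethyl (2Z)-2-bromo-6-methylhepta-2,5-dienoate, via 4-methylpent-3-enal 10 (not isolated), via ethyl bromo(triphenylphosphoranylidene)acetate 11 (not isolated)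
Conditions: 8: Dess–Martin periodinane, pyridine, CH2Cl2, 0 °C, cold NaHCO3/Na2S2O3 wash, solution of 10 used at once; 9: N-bromosuccinimide, CH2Cl2, −20 °C; the two solutions combined, −20 °C → rt
Reagents that add atoms: N-bromosuccinimide, O=C1CCC(=O)N1Br
Why: Dess–Martin oxidation gives the β,γ-unsaturated aldehyde, which is kept cold and unpurified because base or silica would move its double bond into conjugation. Bromination of the stabilised ylide followed by Wittig olefination under neutral conditions should give mainly the Z α-bromo enoate (bromine cis to the chain), the usual outcome for α-halo ester ylides, and the minor isomer is removed by chromatography.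

Step 5
Reactants: 7 6-methoxy-7-prenyl-1-benzofuran; 12 ethyl (2Z)-2-bromo-6-methylhepta-2,5-dienoate
Product: 15 ethyl (2E)-2-(6-methoxy-7-prenyl-1-benzofuran-2-yl)-6-methylhepta-2,5-dienoate, via 2-lithio-6-methoxy-7-prenylbenzofuran 13 (not isolated), via benzofuran-2-ylzinc chloride 14 (not isolated)
Conditions: 7: n-BuLi, THF, −78 °C; ZnCl2, −78 → 0 °C; then 12, Pd(PPh3)4 (5 mol%), THF, rt → 45 °C
Reagents that add atoms: none
Why: C2 lithiation, transmetalation to zinc and Negishi coupling; oxidative addition to zerovalent palladium and reductive elimination go with retention, so the benzofuranyl group takes the place of bromine cis to the chain (Z bromide to E ester, the descriptor changing only through the priority rules). The organozinc is too weakly basic to shift the skipped diene.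

Step 6
Reactants: 15 ethyl (2E)-2-(6-methoxy-7-prenyl-1-benzofuran-2-yl)-6-methylhepta-2,5-dienoate
Product: 16 (2E)-N-methoxy-2-(6-methoxy-7-prenyl-1-benzofuran-2-yl)-N,6-dimethylhepta-2,5-dienamide
Conditions: MeNH(OMe)·HCl, AlMe3, CH2Cl2, 0 → 40 °C; aqueous sodium potassium tartrate work-up
Reagents that add atoms: N,O-dimethylhydroxylamine hydrochloride, CNOC.Cl
Why: Weinreb aminolysis of the ester by the aluminium amide; the reagent is Lewis acidic rather than basic, so the doubly allylic CH2 of the skipped diene is not deprotonated.

Step 7
Reactants: 16 (2E)-N-methoxy-2-(6-methoxy-7-prenyl-1-benzofuran-2-yl)-N,6-dimethylhepta-2,5-dienamide; 17 5-bromo-2-methylpent-2-ene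
Product: 19 (7E)-7-(6-methoxy-7-prenyl-1-benzofuran-2-yl)-2,11-dimethyldodeca-2,7,10-trien-6-one, via 4-methylpent-3-enylmagnesium bromide 18 (not isolated)
Conditions: 17: Mg, THF, rt → 40 °C; then 16, THF, −10 → 0 °C; aq. NH4Cl
Reagents that add atoms: none
Why: Grignard addition to a Weinreb amide stops at the chelated tetrahedral intermediate, so one homoprenyl group is delivered and the enone appears only on work-up, when no organometallic is left for conjugate addition.

Step 8
Reactants: 19 (7E)-7-(6-methoxy-7-prenyl-1-benzofuran-2-yl)-2,11-dimethyldodeca-2,7,10-trien-6-one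
Product: 21 (7E)-5-diazo-7-(6-methoxy-7-prenyl-1-benzofuran-2-yl)-2,11-dimethyldodeca-2,7,10-trien-6-one, via alpha-trifluoroacetyl ketone 20 (not isolated)
Conditions: LiN(SiMe3)2, THF, −78 °C; CF3CO2CH2CF3, −78 °C; then MeSO2N3, Et3N, H2O (1 equiv.), MeCN, rt
Reagents that add atoms: methanesulfonyl azide, CS(=O)(=O)N=[N+]=[N-]
Why: Detrifluoroacetylative diazo transfer: the amide base removes a proton from C5, the only enolisable α-carbon (the γ-CH2 lies trans to the carbonyl, out of reach of the coordinated base); trifluoroacetylation activates C5, and the sulfonyl azide transfers N2 with loss of the trifluoroacetyl group as its sulfonamide.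

Step 9
Reactants: 22 2-chloro-1,1-dimethoxyethane
Product: 24 methoxyethyne, via sodium methoxyacetylide 23 (not isolated)
Conditions: NaNH2 (3 equiv.), liquid NH3, −33 °C; saturated aqueous NaCl, −70 °C; distillation, stored cold
Reagents that add atoms: none
Why: Twofold elimination (HCl, then methanol) with sodium amide gives the acetylide, which is protonated on cold quench; this is the classical preparation of alkoxyacetylenes.

Step 10
Reactants: 21 (7E)-5-diazo-7-(6-methoxy-7-prenyl-1-benzofuran-2-yl)-2,11-dimethyldodeca-2,7,10-trien-6-one; 24 methoxyethyne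
Product: 29 5-methoxy-3-(6-methoxy-7-prenyl-1-benzofuran-2-yl)-2,4-diprenylphenol, via vinylketene 25 (not isolated), via 4-vinylcyclobutenone 26 (not isolated), via dienylketene 27 (not isolated), via cyclohexadienone 28 (not isolated)
Conditions: 24 (5 equiv.), ClCH2CH2Cl, hν (254 nm, low-pressure Hg lamps, quartz, sealed tube), 10 °C; then 80 °C
Reagents that add atoms: none
Why: Irradiation expels N2 and the alkenyl group migrates from the carbonyl carbon to the diazo carbon (photochemical Wolff rearrangement), giving vinylketene 25 with the alkene geometry retained. The ketene carbonyl carbon (future C3′) is attacked by the nucleophilic CH terminus of ynol ether 24 and the ketene α-carbon (future C6′) bonds to the oxygen-bearing alkyne carbon, a polarised [2+2] cycloaddition that gives 3-methoxy-4-vinylcyclobutenone 26. On warming, 26 opens by conrotatory 4π cleavage of the bond between the two former ketene carbons to dienylketene 27, whose 6π electrocyclisation joins the ketene carbon to the vinyl terminus (C2′–C3′) and gives cyclohexadienone 28, which enolises to phenol 29. This is the Danheiser benzannulation in its diazo ketone form, applied to a heteroaryl-substituted vinylketene. Ring B is the only ring closed and it closes by 6π electrocyclisation; the four-membered ring of 26 is transient. No stereocentre remains, since the quaternary carbon of 26 and the sp3 carbon of 28 are racemic and are erased by ring opening and aromatisation. The step needs the rearrangement to outrun carbene chemistry (1,2-hydrogen shift from the neighbouring allylic CH2, addition to the four spectator alkenes), which direct singlet excitation and the high migratory aptitude of an alkenyl group favour, and it needs the [2+2] orientation that the polarity of the ynol ether fixes, placing OMe meta to the new OH with C4′–H between them. The E geometry of 21 keeps the prenyl chain on the outer side of the vinyl terminus, which eases the 6π closure and keeps that alkene away from the ketene, and the excess of 24 limits acylation of the product phenol by the ketene.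

Step 11
Reactants: 29 5-methoxy-3-(6-methoxy-7-prenyl-1-benzofuran-2-yl)-2,4-diprenylphenol
Product: 30 6-methoxy-2-[3-methoxy-5-(oxan-2-yloxy)-2,6-diprenylphenyl]-7-prenyl-1-benzofuran (racemic)
Conditions: 3,4-dihydro-2H-pyran, pyridinium p-toluenesulfonate (10 mol%), CH2Cl2, rt
Reagents that add atoms: 3,4-dihydro-2H-pyran, C1=COCCC1
Why: Acid-catalysed addition of the phenol to the enol ether (tetrahydropyranyl ether formation) masks O3′ as a neutral acetal so that no phenoxide sits on ring B in the next step. The acetal carbon is a new stereocentre, formed racemic and removed in step 13.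

Step 12
Reactants: 30 6-methoxy-2-[3-methoxy-5-(oxan-2-yloxy)-2,6-diprenylphenyl]-7-prenyl-1-benzofuran
Product: 31 2-[3-hydroxy-5-(oxan-2-yloxy)-2,6-diprenylphenyl]-7-prenyl-1-benzofuran-6-ol (racemic)
Conditions: NaSEt (10 equiv.), DMF, 140 °C, argon; aq. NH4Cl
Reagents that add atoms: none
Why: SN2 cleavage of both aryl methyl ethers by ethanethiolate in a dipolar aprotic solvent; each leaving group is a mono-phenoxide on a different ring, the secondary acetal carbon is inert to the thiolate, and the non-acidic medium leaves the three prenyl groups untouched.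

Step 13
Reactants: 31 2-[3-hydroxy-5-(oxan-2-yloxy)-2,6-diprenylphenyl]-7-prenyl-1-benzofuran-6-ol
Product: 32 5-(6-hydroxy-7-prenyl-1-benzofuran-2-yl)-4,6-diprenylbenzene-1,3-diol (target)
Conditions: pyridinium p-toluenesulfonate (20 mol%), MeOH, 45 °C
Reagents that add atoms: none
Why: Mild acid-catalysed transacetalisation of the aryl tetrahydropyranyl ether in methanol releases the last phenol; the pyridinium salt is too weak an acid to protonate the prenyl alkenes and close chromans at this temperature.

## Compound list

1 | 6-methoxy-1-benzofuran | COc1ccc2ccoc2c1 | starting material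
2 | (6-methoxy-1-benzofuran-2-yl)lithium | [Li]c1cc2ccc(OC)cc2o1 | intermediate
3 | (6-methoxy-1-benzofuran-2-yl)trimethylsilane | COc1ccc2cc([Si](C)(C)C)oc2c1 | intermediate
4 | 1-bromo-3-methylbut-2-ene (prenyl bromide) | CC(C)=CCBr | starting material
5 | [6-methoxy-2-(trimethylsilyl)-1-benzofuran-7-yl]lithium | COc1ccc2cc([Si](C)(C)C)oc2c1[Li] | intermediate
6 | (6-methoxy-7-prenyl-1-benzofuran-2-yl)trimethylsilane | COc1ccc2cc([Si](C)(C)C)oc2c1CC=C(C)C | intermediate
7 | 6-methoxy-7-prenyl-1-benzofuran | COc1ccc2ccoc2c1CC=C(C)C | intermediate
8 | 4-methylpent-3-en-1-ol | CC(C)=CCCO | starting material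
9 | ethyl (triphenylphosphoranylidene)acetate | CCOC(=O)C=P(c1ccccc1)(c1ccccc1)c1ccccc1 | starting material
10 | 4-methylpent-3-enal | CC(C)=CCC=O | intermediate
11 | ethyl bromo(triphenylphosphoranylidene)acetate | CCOC(=O)C(Br)=P(c1ccccc1)(c1ccccc1)c1ccccc1 | intermediate
12 | ethyl (2Z)-2-bromo-6-methylhepta-2,5-dienoate | CCOC(=O)/C(Br)=C/CC=C(C)C | intermediate
13 | (6-methoxy-7-prenyl-1-benzofuran-2-yl)lithium | [Li]c1cc2ccc(OC)c(CC=C(C)C)c2o1 | intermediate
14 | chloro(6-methoxy-7-prenyl-1-benzofuran-2-yl)zinc | Cl[Zn]c1cc2ccc(OC)c(CC=C(C)C)c2o1 | intermediate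
15 | ethyl (2E)-2-(6-methoxy-7-prenyl-1-benzofuran-2-yl)-6-methylhepta-2,5-dienoate | CCOC(=O)/C(=C/CC=C(C)C)c1cc2ccc(OC)c(CC=C(C)C)c2o1 | intermediate
16 | (2E)-N-methoxy-2-(6-methoxy-7-prenyl-1-benzofuran-2-yl)-N,6-dimethylhepta-2,5-dienamide | CON(C)C(=O)/C(=C/CC=C(C)C)c1cc2ccc(OC)c(CC=C(C)C)c2o1 | intermediate
17 | 5-bromo-2-methylpent-2-ene | CC(C)=CCCBr | starting material
18 | bromo(4-methylpent-3-en-1-yl)magnesium | CC(C)=CCC[Mg]Br | intermediate
19 | (7E)-7-(6-methoxy-7-prenyl-1-benzofuran-2-yl)-2,11-dimethyldodeca-2,7,10-trien-6-one | CC(C)=CCCC(=O)/C(=C/CC=C(C)C)c1cc2ccc(OC)c(CC=C(C)C)c2o1 | intermediate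
20 | (5E)-1,1,1-trifluoro-5-(6-methoxy-7-prenyl-1-benzofuran-2-yl)-9-methyl-3-prenyldeca-5,8-diene-2,4-dione (racemic) | CC(C)=CCC(C(=O)C(F)(F)F)C(=O)/C(=C/CC=C(C)C)c1cc2ccc(OC)c(CC=C(C)C)c2o1 | intermediate
21 | (7E)-5-diazo-7-(6-methoxy-7-prenyl-1-benzofuran-2-yl)-2,11-dimethyldodeca-2,7,10-trien-6-one | CC(C)=CCC(=[N+]=[N-])C(=O)/C(=C/CC=C(C)C)c1cc2ccc(OC)c(CC=C(C)C)c2o1 | intermediate
22 | 2-chloro-1,1-dimethoxyethane | COC(CCl)OC | starting material
23 | sodium methoxyacetylide | [Na+].[C-]#COC | intermediate
24 | methoxyethyne | COC#C | intermediate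
25 | (3Z)-3-(6-methoxy-7-prenyl-1-benzofuran-2-yl)-7-methyl-2-prenylocta-1,3,6-trien-1-one (vinylketene) | O=C=C(CC=C(C)C)/C(=C/CC=C(C)C)c1cc2ccc(OC)c(CC=C(C)C)c2o1 | intermediate
26 | 3-methoxy-4-[(1Z)-1-(6-methoxy-7-prenyl-1-benzofuran-2-yl)-5-methylhexa-1,4-dien-1-yl]-4-prenylcyclobut-2-en-1-one (racemic) | O=C1C=C(OC)C1(CC=C(C)C)/C(=C/CC=C(C)C)c1cc2ccc(OC)c(CC=C(C)C)c2o1 | intermediate
27 | (3E,5Z)-3-methoxy-5-(6-methoxy-7-prenyl-1-benzofuran-2-yl)-9-methyl-4-prenyldeca-1,3,5,8-tetraen-1-one (dienylketene) | O=C=C/C(OC)=C(CC=C(C)C)\C(=C\CC=C(C)C)c1cc2ccc(OC)c(CC=C(C)C)c2o1 | intermediate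
28 | 3-methoxy-5-(6-methoxy-7-prenyl-1-benzofuran-2-yl)-4,6-diprenylcyclohexa-2,4-dien-1-one (racemic) | O=C1C=C(OC)C(CC=C(C)C)=C(c2cc3ccc(OC)c(CC=C(C)C)c3o2)C1CC=C(C)C | intermediate
29 | 5-methoxy-3-(6-methoxy-7-prenyl-1-benzofuran-2-yl)-2,4-diprenylphenol | COc1cc(O)c(CC=C(C)C)c(-c2cc3ccc(OC)c(CC=C(C)C)c3o2)c1CC=C(C)C | intermediate
30 | 6-methoxy-2-[3-methoxy-5-(oxan-2-yloxy)-2,6-diprenylphenyl]-7-prenyl-1-benzofuran (racemic) | COc1cc(OC2CCCCO2)c(CC=C(C)C)c(-c2cc3ccc(OC)c(CC=C(C)C)c3o2)c1CC=C(C)C | intermediate
31 | 2-[3-hydroxy-5-(oxan-2-yloxy)-2,6-diprenylphenyl]-7-prenyl-1-benzofuran-6-ol (racemic) | Oc1cc(OC2CCCCO2)c(CC=C(C)C)c(-c2cc3ccc(O)c(CC=C(C)C)c3o2)c1CC=C(C)C | intermediate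
32 | 5-[6-hydroxy-7-(3-methylbut-2-en-1-yl)-1-benzofuran-2-yl]-4,6-bis(3-methylbut-2-en-1-yl)benzene-1,3-diol | CC(C)=CCc1c(O)cc(O)c(CC=C(C)C)c1-c1cc2ccc(O)c(CC=C(C)C)c2o1 | target

## Step count and least certain steps

Total step count: 13. Longest linear sequence: 11 steps (1, 2, 3, 5, 6, 7, 8, 10, 11, 12, 13); steps 4 and 9 are side branches.

**Step 10 (key step).** After loss of N2 the acyl carbene may undergo a 1,2-hydrogen shift from the neighbouring allylic CH2, or add to one of the alkenes, instead of rearranging. An α-substituted acyclic diazo ketone populates conformers in which concerted migration is less favoured. Over-irradiation of the strongly absorbing benzofuranyl-vinyl chromophore and acylation of the product phenol by unreacted ketene are further losses. The fallback makes the same vinylketene thermally, without a carbene, and sets out from 7: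
- Lithiation as in step 5 and acylation with N-methoxy-N-methylcarbamoyl chloride would give N,6-dimethoxy-N-methyl-7-prenyl-1-benzofuran-2-carboxamide F1.
- Grignard reagent 18 would convert it into 1-(6-methoxy-7-prenyl-1-benzofuran-2-yl)-5-methylhex-4-en-1-one F2.
- Horner–Wadsworth–Emmons olefination with triethyl phosphonoacetate and NaH would give ethyl 3-(6-methoxy-7-prenyl-1-benzofuran-2-yl)-7-methylocta-2,6-dienoate F3.
- LiN(iPr)2 in THF/DMPU would remove a γ-proton, and α-alkylation of the dienolate with prenyl bromide 4 would give the deconjugated ester ethyl 3-(6-methoxy-7-prenyl-1-benzofuran-2-yl)-7-methyl-2-prenylocta-3,6-dienoate F4.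
- LiOH would give 3-(6-methoxy-7-prenyl-1-benzofuran-2-yl)-7-methyl-2-prenylocta-3,6-dienoic acid F5, and 1-chloro-N,N,2-trimethylprop-1-en-1-amine the acid chloride 3-(6-methoxy-7-prenyl-1-benzofuran-2-yl)-7-methyl-2-prenylocta-3,6-dienoyl chloride F6.
- Et3N in toluene in the presence of 24 would eliminate HCl to the vinylketene (25 and its geometric isomer), and the same [2+2], 4π and 6π sequence at 20 → 80 °C returns to the route at 29.

**Step 12.** Loss of the acetal at 140 °C, thermally or by slow attack of the thiolate, would regenerate a phenoxide on ring B and stall the removal of the O5′ methyl group. The fallback removes the need for SN2 at O5′ and sets out from 21: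
- The benzannulation is run with tert-butoxyethyne F7 in place of 24, with the excess alkyne evaporated before the thermal stage because it loses isobutene on heating. This would give 5-tert-butoxy-3-(6-methoxy-7-prenyl-1-benzofuran-2-yl)-2,4-diprenylphenol F8.
- NaSEt in DMF would then cleave only the ring A methyl ether, for which the ring B phenoxide is no obstacle, giving 2-(3-tert-butoxy-5-hydroxy-2,6-diprenylphenyl)-7-prenyl-1-benzofuran-6-ol F9.
- Aqueous H3PO4 (85%) in toluene at rt, an acid weaker than trifluoroacetic acid, would remove the tert-butyl group as isobutene and return to the route at 32. If the tert-butyl ether were already lost under the thiolate conditions, the sequence would simply be one step shorter.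

**Step 8.** Removal of the doubly allylic γ-proton in competition with the α′-proton would move the C7=C8 double bond out of the skipped position, and acylation at the α′-carbon next to the crowded enone may be incomplete. The fallback introduces the diazo carbon as a preformed diazoalkane and sets out from 15:
- LiOH would give (2E)-2-(6-methoxy-7-prenyl-1-benzofuran-2-yl)-6-methylhepta-2,5-dienoic acid F10, and 1-chloro-N,N,2-trimethylprop-1-en-1-amine the acid chloride (2E)-2-(6-methoxy-7-prenyl-1-benzofuran-2-yl)-6-methylhepta-2,5-dienoyl chloride F11.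
- Separately, aldehyde 10 and tosylhydrazine would give 4-methyl-N'-(4-methylpent-3-en-1-ylidene)benzenesulfonohydrazide F12, whose sodium salt on vacuum pyrolysis (Bamford–Stevens) would give 5-diazo-2-methylpent-2-ene F13.
- Acylation of F13 (2.2 equiv., Et2O, −20 °C, no amine base) by F11 returns to the route at 21.

**Step 2.** Metalation may occur in part at C5 or C3, and the allylation may proceed with allylic transposition to the 1,1-dimethylallyl isomer. The fallback places the prenyl group by a sigmatropic shift and sets out from 1:
- NaSEt in DMF would give 1-benzofuran-6-ol F14.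
- 3-Chloro-3-methylbut-1-yne, DBU and CuCl2 (1 mol%) in MeCN would give 6-[(2-methylbut-3-yn-2-yl)oxy]-1-benzofuran F15.
- Semihydrogenation over Pd/CaCO3 poisoned with Pb(OAc)2 and quinoline would give 6-[(2-methylbut-3-en-2-yl)oxy]-1-benzofuran F16.
- Aromatic Claisen rearrangement in N,N-diethylaniline at 190 °C, directed to C7 by the higher bond order of C6–C7, would give 7-prenyl-1-benzofuran-6-ol F17.
- MeI and K2CO3 in acetone return to the route at 7.

## Further compounds

F1 | step 10 | N,6-dimethoxy-N-methyl-7-prenyl-1-benzofuran-2-carboxamide | CON(C)C(=O)c1cc2ccc(OC)c(CC=C(C)C)c2o1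
F2 | step 10 | 1-(6-methoxy-7-prenyl-1-benzofuran-2-yl)-5-methylhex-4-en-1-one | CC(C)=CCCC(=O)c1cc2ccc(OC)c(CC=C(C)C)c2o1
F3 | step 10 | ethyl 3-(6-methoxy-7-prenyl-1-benzofuran-2-yl)-7-methylocta-2,6-dienoate (mixture of alkene isomers) | CCOC(=O)C=C(CCC=C(C)C)c1cc2ccc(OC)c(CC=C(C)C)c2o1
F4 | step 10 | ethyl 3-(6-methoxy-7-prenyl-1-benzofuran-2-yl)-7-methyl-2-prenylocta-3,6-dienoate (racemic, mixture of alkene isomers) | CCOC(=O)C(CC=C(C)C)C(=CCC=C(C)C)c1cc2ccc(OC)c(CC=C(C)C)c2o1
F5 | step 10 | 3-(6-methoxy-7-prenyl-1-benzofuran-2-yl)-7-methyl-2-prenylocta-3,6-dienoic acid (racemic, mixture of alkene isomers) | OC(=O)C(CC=C(C)C)C(=CCC=C(C)C)c1cc2ccc(OC)c(CC=C(C)C)c2o1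
F6 | step 10 | 3-(6-methoxy-7-prenyl-1-benzofuran-2-yl)-7-methyl-2-prenylocta-3,6-dienoyl chloride (racemic, mixture of alkene isomers) | O=C(Cl)C(CC=C(C)C)C(=CCC=C(C)C)c1cc2ccc(OC)c(CC=C(C)C)c2o1
F7 | step 12 | tert-butoxyethyne | CC(C)(C)OC#C
F8 | step 12 | 5-tert-butoxy-3-(6-methoxy-7-prenyl-1-benzofuran-2-yl)-2,4-diprenylphenol | CC(C)(C)Oc1cc(O)c(CC=C(C)C)c(-c2cc3ccc(OC)c(CC=C(C)C)c3o2)c1CC=C(C)C
F9 | step 12 | 2-(3-tert-butoxy-5-hydroxy-2,6-diprenylphenyl)-7-prenyl-1-benzofuran-6-ol | CC(C)(C)Oc1cc(O)c(CC=C(C)C)c(-c2cc3ccc(O)c(CC=C(C)C)c3o2)c1CC=C(C)C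
F10 | step 8 | (2E)-2-(6-methoxy-7-prenyl-1-benzofuran-2-yl)-6-methylhepta-2,5-dienoic acid | OC(=O)/C(=C/CC=C(C)C)c1cc2ccc(OC)c(CC=C(C)C)c2o1
F11 | step 8 | (2E)-2-(6-methoxy-7-prenyl-1-benzofuran-2-yl)-6-methylhepta-2,5-dienoyl chloride | O=C(Cl)/C(=C/CC=C(C)C)c1cc2ccc(OC)c(CC=C(C)C)c2o1
F12 | step 8 | 4-methyl-N'-(4-methylpent-3-en-1-ylidene)benzenesulfonohydrazide | CC(C)=CCC=NNS(=O)(=O)c1ccc(C)cc1
F13 | step 8 | 5-diazo-2-methylpent-2-ene | CC(C)=CCC=[N+]=[N-]
F14 | step 2 | 1-benzofuran-6-ol | Oc1ccc2ccoc2c1
F15 | step 2 | 6-[(2-methylbut-3-yn-2-yl)oxy]-1-benzofuran | C#CC(C)(C)Oc1ccc2ccoc2c1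
F16 | step 2 | 6-[(2-methylbut-3-en-2-yl)oxy]-1-benzofuran | C=CC(C)(C)Oc1ccc2ccoc2c1
F17 | step 2 | 7-prenyl-1-benzofuran-6-ol | Oc1ccc2ccoc2c1CC=C(C)C
A1 | alternative 1 | {[2-hydroxy-4-(methoxymethoxy)-3-prenylphenyl]methyl}trimethylammonium iodide | COCOc1ccc(C[N+](C)(C)C)c(O)c1CC=C(C)C.[I-]
A2 | alternative 1 | 1-{[3,5-bis(methoxymethoxy)-2,6-diprenylphenyl]methyl}thiolan-1-ium bromide | COCOc1cc(OCOC)c(CC=C(C)C)c(C[S+]2CCCC2)c1CC=C(C)C.[Br-]
A3 | alternative 1 | 2-[3,5-bis(methoxymethoxy)-2,6-diprenylphenyl]-6-(methoxymethoxy)-7-prenyl-2,3-dihydro-1-benzofuran (racemic) | COCOc1ccc2c(c1CC=C(C)C)OC(c1c(CC=C(C)C)c(OCOC)cc(OCOC)c1CC=C(C)C)C2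
A4 | alternative 2 | methyl 2,6-bis[(2-methylbut-3-en-2-yl)oxy]-4-{6-[(2-methylbut-3-en-2-yl)oxy]-1-benzofuran-2-yl}benzoate | COC(=O)c1c(OC(C)(C)C=C)cc(-c2cc3ccc(OC(C)(C)C=C)cc3o2)cc1OC(C)(C)C=C
A5 | alternative 2 | methyl 2,6-dihydroxy-4-(6-hydroxy-7-prenyl-1-benzofuran-2-yl)-3,5-diprenylbenzoate | COC(=O)c1c(O)c(CC=C(C)C)c(-c2cc3ccc(O)c(CC=C(C)C)c3o2)c(CC=C(C)C)c1O
A6 | alternative 3 | 1-({(1Z)-1-[3,5-bis(methoxymethoxy)-2,6-diprenylphenyl]-2-bromoethenyl}oxy)-3-(methoxymethoxy)-2-prenylbenzene | Br/C=C(\Oc1cccc(OCOC)c1CC=C(C)C)c1c(CC=C(C)C)c(OCOC)cc(OCOC)c1CC=C(C)C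
A7 | alternative 3 | 2-[3,5-bis(methoxymethoxy)-2,6-diprenylphenyl]-6-(methoxymethoxy)-7-prenyl-1-benzofuran | CC(C)=CCc1c(OCOC)cc(OCOC)c(CC=C(C)C)c1-c1cc2ccc(OCOC)c(CC=C(C)C)c2o1
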